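**Plan**

Ring atoms carry daucane numbers: C1 (quaternary, CH3), C2, C3, C4 (C(OH)iPr), C5 (ring-fusion CH), C6 (CH–O-veratroyl), C7 (CH2), C8 (=C–CH3), C9 (=CH), C10 (CH–O-angeloyl); β is the face of the C1 methyl group.
Retrosynthesis: first the two ester C–O bonds (C10 angelate by invertive esterification, C6 veratrate by acylation); then C7–C8 and C1–C5 together, a (4+3) disconnection of the hydroazulene to an acyclic epoxy enol silane that carries a 2-silyloxy diene; then C3–C4 (sp3–sp2 coupling) and C1–C10 (crotylation).
Enabling feature: in the seven-membered ring C5–C6(O)–C7 is a 2-oxyallyl unit and C1–C10(O)–C9=C8 a 2-oxy-diene; the C4 carbinol sits next to the allyl terminus C5 (retron of an α,β-epoxy ketone); the cyclopentane C1–C2–C3–C4–C5 is a three-atom tether between allyl and diene termini.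
Forward: crotylation, B-alkyl Suzuki coupling, Sharpless epoxidation, conversion to an epoxy diketone and its bis(enol silane); both rings then close in one operation from the open chain; Saegusa oxidation, two reductions and two esterifications finish the target.
Stereochemistry: C4 by Sharpless epoxidation (the only catalyst-set centre); C5 (inversion at the epoxide) and C1 (trans ring fusion) relayed in the cascade; C6 by hydroxyl-directed reduction from O4; C10 by hydride addition anti to the C1 methyl followed by Mitsunobu inversion; the Z angelate is bought as angelic acid.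

Key step: step 11

Remark: 4-methylpent-2-yn-1-ol (5) is taken as a catalogue compound.
Remark: 3, 4, 8, 9 and 10–14 are carried as stereoisomer mixtures at the carbons that become C1 and C10 (12 and 13 also at the carbinol that becomes C6); all of these are planar before step 11.

**Step 1**
Reactants: 1 (E)-but-2-enal (crotonaldehyde); 2 (E)-1-bromobut-2-ene (crotyl bromide)
Product: 3 (5E)-3-methylhepta-1,5-dien-4-ol (racemic diastereomer mixture)
Conditions: Zn dust, THF/sat. aq NH4Cl, 0 °C to rt
Reagents that add atoms: none
Why: Barbier crotylation, in which the crotylzinc species adds 1,2 to the enal through its γ-carbon, should place the future C1 methyl branch next to a terminal vinyl group; both new stereocentres are uncontrolled and are removed later (steps 9 and 10).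

**Step 2**
Reactants: 3 (5E)-3-methylhepta-1,5-dien-4-ol
Product: 4 tert-butyl{[(5E)-3-methylhepta-1,5-dien-4-yl]oxy}dimethylsilane
Conditions: TBSCl, imidazole, DMF, rt
Reagents that add atoms: tert-butyldimethylsilyl chloride, CC(C)(C)[Si](C)(C)Cl
Why: Standard silylation of a secondary alcohol; it masks this allylic alcohol so that only the primary allylic alcohol of 9 directs the titanium epoxidation in step 5.

**Step 3**
Reactants: 5 4-methylpent-2-yn-1-ol
Product: 7 (2Z)-3-iodo-4-methylpent-2-en-1-ol, via sodium alkenylalanate 6 (not isolated)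
Conditions: Red-Al, THF, 0 °C to rt; then I2, THF, −78 to 0 °C
Reagents that add atoms: Red-Al, [Na+].COCCO[AlH2-]OCCOC (its aluminium stays only in 6); iodine, II
Why: Hydroxyl-directed trans-hydroalumination of the propargylic alcohol should give the five-membered alkenylalanate with aluminium on C3, and iodinolysis with retention then puts iodine cis to CH2OH and the isopropyl group trans.

**Step 4**
Reactants: 4 tert-butyl{[(5E)-3-methylhepta-1,5-dien-4-yl]oxy}dimethylsilane; 7 (2Z)-3-iodo-4-methylpent-2-en-1-ol
Product: 9 (2E,8E)-7-[(tert-butyldimethylsilyl)oxy]-6-methyl-3-(propan-2-yl)deca-2,8-dien-1-ol, via B-alkyl-9-BBN 8 (not isolated)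
Conditions: 9-BBN-H, THF, 0 °C to rt; then 7, Pd(dppf)Cl2 (5 mol%), AsPh3, Cs2CO3, DMF/H2O, rt
Reagents that add atoms: 9-borabicyclo[3.3.1]nonane, B1C2CCCC1CCC2 (stays only in 8)
Why: 9-BBN should hydroborate only the terminal vinyl group (anti-Markovnikov), and B-alkyl Suzuki–Miyaura coupling with the alkenyl iodide proceeds with retention of geometry, so the new chain (C3–C2–C1) ends up cis to CH2OH.

**Step 5**
Reactants: 9 (2E,8E)-7-[(tert-butyldimethylsilyl)oxy]-6-methyl-3-(propan-2-yl)deca-2,8-dien-1-ol
Product: 10 [(2R,3R)-3-{(5E)-4-[(tert-butyldimethylsilyl)oxy]-3-methylhept-5-en-1-yl}-3-(propan-2-yl)oxiran-2-yl]methanol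
Conditions: Ti(OiPr)4 (10 mol%), D-(−)-diethyl tartrate (12 mol%), t-BuOOH, 4 Å MS, CH2Cl2, −20 °C
Reagents that add atoms: tert-butyl hydroperoxide, CC(C)(C)OO
Why: Sharpless asymmetric epoxidation of a 3,3-disubstituted primary allylic alcohol; with the D-(−)-tartrate the oxygen should be delivered to the face that gives the (2R,3R)-epoxide, which fixes C4 of the target and the epoxide configuration at the future C5, while the silylated allylic ether is not a substrate.

**Step 6**
Reactants: 10 the (2R,3R)-epoxy alcohol
Product: 11 (2S,3R)-3-{(5E)-4-[(tert-butyldimethylsilyl)oxy]-3-methylhept-5-en-1-yl}-3-(propan-2-yl)oxirane-2-carbaldehyde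
Conditions: Dess–Martin periodinane, NaHCO3, CH2Cl2, 0 °C to rt
Reagents that add atoms: none
Why: Buffered Dess–Martin oxidation of a primary epoxy alcohol to the epoxy aldehyde should leave the acid-sensitive trisubstituted epoxide and its configuration untouched.

**Step 7**
Reactants: 11 the epoxy aldehyde
Product: 12 1-[(2R,3R)-3-{(5E)-4-[(tert-butyldimethylsilyl)oxy]-3-methylhept-5-en-1-yl}-3-(propan-2-yl)oxiran-2-yl]ethan-1-ol (carbinol epimers)
Conditions: MeMgBr, THF, −78 °C; aq NH4Cl
Reagents that add atoms: methylmagnesium bromide, C[Mg]Br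
Why: Grignard addition to the aldehyde at low temperature brings in C7; the configuration of the new carbinol is irrelevant because it is oxidised in step 9.

**Step 8**
Reactants: 12 the silyl-protected epoxy alcohol
Product: 13 (5E)-1-[(2R,3R)-3-(1-hydroxyethyl)-2-(propan-2-yl)oxiran-2-yl]-3-methylhept-5-en-4-ol
Conditions: TBAF, AcOH, THF, rt
Reagents that add atoms: none
Why: Fluoride desilylation buffered with acetic acid should free the secondary allylic alcohol without generating the alkoxide that could start a Payne rearrangement of the epoxy alcohol.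

**Step 9**
Reactants: 13 the epoxy diol
Product: 14 1-[(2S,3R)-3-[(5E)-3-methyl-4-oxohept-5-en-1-yl]-3-(propan-2-yl)oxiran-2-yl]ethan-1-one
Conditions: Dess–Martin periodinane (3 equiv), NaHCO3, CH2Cl2, rt
Reagents that add atoms: none
Why: Double Dess–Martin oxidation should convert both secondary alcohols at once, giving the epoxy methyl ketone (C6) and the (E)-propenyl ketone (C10).

**Step 10**
Reactants: 14 the epoxy diketone
Product: 15 triethyl({1-[(2S,3R)-3-{(5E)-3-methyl-4-[(triethylsilyl)oxy]hepta-3,5-dien-1-yl}-3-(propan-2-yl)oxiran-2-yl]ethenyl}oxy)silane (3E/3Z mixture)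
Conditions: LDA (2.4 equiv), TESCl (3 equiv, present from the start), THF, −78 °C; Et3N, pentane, filtration
Reagents that add atoms: chlorotriethylsilane, CC[Si](CC)(CC)Cl
Why: Kinetic deprotonation with internal silyl quench should remove a methyl proton of the epoxy ketone (its only readily enolisable site) and the α′ methine proton of the enone (α′ rather than γ), giving the epoxy enol silane and the cross-conjugated 2-silyloxy diene; the C1 centre is erased here and the geometry of the new tetrasubstituted enol ether is of no consequence.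

**Step 11**
Reactants: 15 the epoxy bis(enol silane)
Product: 17 4β,10-bis[(triethylsilyl)oxy]-5αH-dauc-9-en-6-one (trans-fused, C8 epimers), via 2-(triethylsilyloxy)allyl cation triflate 16 (not isolated)
Conditions: TESOTf (10 mol%), CH2Cl2, −78 °C; Et3N quench
Reagents that add atoms: triethylsilyl trifluoromethanesulfonate, CC[Si](CC)(CC)OS(=O)(=O)C(F)(F)F (catalytic; its silyl group is carried by 16 and released again)
Why: Catalytic TESOTf silylates the epoxide oxygen of 15; the C5–O bond, which is allylic to the enol silane, opens towards the 2-(silyloxy)allyl cation 16 (C5–C6–C7), and this is captured across C1 and C8 of the tethered 2-silyloxy diene, after which the silyl cation on the C6 oxygen is released and carries the chain, so that the step is an isomerisation. The closest known reaction type is the silyl-triflate-catalysed intramolecular (4+3) cycloaddition of epoxy enol silanes with tethered dienes, in which the epoxide configuration is passed on to the cycloadduct; with this electron-rich diene the two bonds probably form asynchronously, C1–C5 first (Mukaiyama-type alkylation) and C7–C8 second (intramolecular Mukaiyama–Michael addition to the silyloxocarbenium ion). The cyclopentane closes by 5-exo attack of the enol-silane carbon C1 on the allyl terminus C5 (both π systems stay outside the new ring), and the cycloheptene closes by 7-(enolendo)-endo-trig attack of C7 on C8, the (4+3) mode, whereas the competing 1,2-closure of C7 on C10 to a (3+2) adduct would be a disfavoured 5-(enolendo)-exo-trig process. C4 keeps the configuration from step 5 because its C–O bond is not broken, and C5 is set by entry of C1 anti to the departing oxygen (inversion); a fully ionised cation should give the same C5 epimer, since A(1,3) strain keeps the isopropyl group of C4 on the side of H-5 and the oxygen next to the allyl arm in the closing conformer. C1 is set by the extended (exo) arrangement, in which the silyloxy-bearing carbons C6 and C10 avoid the near-eclipsed contact of the compact alternative; this should give the trans ring fusion with CH3 cis to the C4 oxygen, while the C8 centre and the E/Z geometry of the diene at C1 do not matter because C8 becomes sp2 in step 12 and the C1–C10 bond can rotate after the first bond is made. The step needs opening at C5 and not at the tertiary C4, which the enol silane on C6 secures, and trans-selective capture, which the three-atom tether and the bulk at C6 and C10 secure.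

**Step 12**
Reactants: 17 the (4+3) adduct
Product: 19 4β-hydroxy-5αH-dauc-8-ene-6,10-dione, via silyl ether enedione 18 (not isolated)
Conditions: Pd(OAc)2 (1.1 equiv), MeCN, rt; then HF·pyridine, 0 °C
Reagents that add atoms: none
Why: Saegusa–Ito oxidation (palladium enolate at C9, syn β-hydride elimination of H-8) should turn the enol silane into the Δ8 enone and remove the C8 stereocentre, and HF·pyridine then cleaves the tertiary silyl ether under non-basic conditions that avoid epimerisation at C5 and β-elimination of O4.

**Step 13**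
Reactants: 19 the hydroxy enedione
Product: 20 4β,6α-dihydroxy-5αH-dauc-8-en-10-one
Conditions: Me4NBH(OAc)3, MeCN/AcOH (1:1), −30 °C
Reagents that add atoms: none
Why: Evans–Saksena hydroxyl-directed reduction: the C4 hydroxyl binds boron and delivers hydride intramolecularly to the β face of the C6 ketone, which should give the 6α-alcohol, while the C10 enone has no hydroxyl within reach and is not reduced by the triacetoxyborohydride.

**Step 14**
Reactants: 20 the diol enone; 21 3,4-dimethoxybenzoyl chloride (veratroyl chloride)
Product: 22 4β-hydroxy-10-oxo-5αH-dauc-8-en-6α-yl 3,4-dimethoxybenzoate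
Conditions: Et3N, DMAP (cat.), CH2Cl2, 0 °C to rt
Reagents that add atoms: none
Why: DMAP-catalysed acylation should take place only at the secondary C6 hydroxyl, the tertiary C4 hydroxyl being inert under these conditions.

**Step 15**
Reactants: 22 the veratrate enone
Product: 23 4β,10β-dihydroxy-5αH-dauc-8-en-6α-yl 3,4-dimethoxybenzoate
Conditions: NaBH4, CeCl3·7H2O, MeOH, −78 °C
Reagents that add atoms: none
Why: Luche 1,2-reduction; hydride should add to C10 from the α face, anti to the pseudoaxial C1 methyl group on the neighbouring carbon, giving the 10β-alcohol (OH cis to CH3), which is the epimer needed for an invertive esterification.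

**Step 16**
Reactants: 23 the 10β-alcohol; 24 (2Z)-2-methylbut-2-enoic acid (angelic acid)
Product: 25 10α-(angeloyloxy)-4β-hydroxy-5αH-dauc-8-en-6α-yl 3,4-dimethoxybenzoate (target)
Conditions: PPh3, DIAD, THF, 0 °C to rt
Reagents that add atoms: none
Why: Mitsunobu esterification with inversion: the angelate should attack C10 of the alkoxyphosphonium ion from the α face (anti to the C1 methyl), giving the 10α-ester, while the neutral, cold conditions avoid Z-to-E isomerisation to the tiglate and leave the tertiary alcohol untouched.

**Compound list**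

1 | (E)-but-2-enal (crotonaldehyde) | C/C=C/C=O | starting material
2 | (E)-1-bromobut-2-ene (crotyl bromide) | C/C=C/CBr | starting material
3 | (5E)-3-methylhepta-1,5-dien-4-ol (diastereomer mixture) | C=CC(C)C(O)/C=C/C | intermediate
4 | tert-butyl{[(5E)-3-methylhepta-1,5-dien-4-yl]oxy}dimethylsilane | C=CC(C)C(O[Si](C)(C)C(C)(C)C)/C=C/C | intermediate
5 | 4-methylpent-2-yn-1-ol | CC(C)C#CCO | starting material
6 | sodium 2,2-bis(2-methoxyethoxy)-3-(propan-2-yl)-2,5-dihydro-1,2-oxaaluminol-2-uide (cyclic alkenylalanate, formed in the flask) | CC(C)C1=CCO[Al-]1(OCCOC)OCCOC.[Na+] | intermediate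
7 | (2Z)-3-iodo-4-methylpent-2-en-1-ol | CC(C)/C(I)=C/CO | intermediate
8 | 9-{(5E)-4-[(tert-butyldimethylsilyl)oxy]-3-methylhept-5-en-1-yl}-9-borabicyclo[3.3.1]nonane (formed in the flask) | C/C=C/C(O[Si](C)(C)C(C)(C)C)C(C)CCB1C2CCCC1CCC2 | intermediate
9 | (2E,8E)-7-[(tert-butyldimethylsilyl)oxy]-6-methyl-3-(propan-2-yl)deca-2,8-dien-1-ol | CC(C)/C(CCC(C)C(O[Si](C)(C)C(C)(C)C)/C=C/C)=C/CO | intermediate
10 | [(2R,3R)-3-{(5E)-4-[(tert-butyldimethylsilyl)oxy]-3-methylhept-5-en-1-yl}-3-(propan-2-yl)oxiran-2-yl]methanol | OC[C@H]1O[C@]1(CCC(C)C(O[Si](C)(C)C(C)(C)C)/C=C/C)C(C)C | intermediate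
11 | (2S,3R)-3-{(5E)-4-[(tert-butyldimethylsilyl)oxy]-3-methylhept-5-en-1-yl}-3-(propan-2-yl)oxirane-2-carbaldehyde | O=C[C@H]1O[C@]1(CCC(C)C(O[Si](C)(C)C(C)(C)C)/C=C/C)C(C)C | intermediate
12 | 1-[(2R,3R)-3-{(5E)-4-[(tert-butyldimethylsilyl)oxy]-3-methylhept-5-en-1-yl}-3-(propan-2-yl)oxiran-2-yl]ethan-1-ol (carbinol epimers) | CC(O)[C@H]1O[C@]1(CCC(C)C(O[Si](C)(C)C(C)(C)C)/C=C/C)C(C)C | intermediate
13 | (5E)-1-[(2R,3R)-3-(1-hydroxyethyl)-2-(propan-2-yl)oxiran-2-yl]-3-methylhept-5-en-4-ol | CC(O)[C@H]1O[C@]1(CCC(C)C(O)/C=C/C)C(C)C | intermediate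
14 | 1-[(2S,3R)-3-[(5E)-3-methyl-4-oxohept-5-en-1-yl]-3-(propan-2-yl)oxiran-2-yl]ethan-1-one | CC(=O)[C@H]1O[C@]1(CCC(C)C(=O)/C=C/C)C(C)C | intermediate
15 | triethyl({1-[(2S,3R)-3-{(5E)-3-methyl-4-[(triethylsilyl)oxy]hepta-3,5-dien-1-yl}-3-(propan-2-yl)oxiran-2-yl]ethenyl}oxy)silane (3E/3Z mixture) | C=C(O[Si](CC)(CC)CC)[C@H]1O[C@]1(CCC(C)=C(O[Si](CC)(CC)CC)/C=C/C)C(C)C | intermediate
16 | 2-(triethylsilyloxy)allyl cation (C5–C6–C7) with O4 silylated, as its triflate (formed in the flask) | C=C(O[Si](CC)(CC)CC)[CH+][C@](CCC(C)=C(O[Si](CC)(CC)CC)/C=C/C)(O[Si](CC)(CC)CC)C(C)C.[O-]S(=O)(=O)C(F)(F)F | intermediate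
17 | 4β,10-bis[(triethylsilyl)oxy]-5αH-dauc-9-en-6-one (trans-fused, 1β-CH3, C8 epimers) | CC[Si](CC)(CC)OC1=CC(C)CC(=O)[C@@H]2[C@]1(C)CC[C@@]2(O[Si](CC)(CC)CC)C(C)C | intermediate
18 | 4β-[(triethylsilyl)oxy]-5αH-dauc-8-ene-6,10-dione (formed in the flask) | O=C1C=C(C)CC(=O)[C@@H]2[C@]1(C)CC[C@@]2(O[Si](CC)(CC)CC)C(C)C | intermediate
19 | 4β-hydroxy-5αH-dauc-8-ene-6,10-dione | O=C1C=C(C)CC(=O)[C@@H]2[C@]1(C)CC[C@@]2(O)C(C)C | intermediate
20 | 4β,6α-dihydroxy-5αH-dauc-8-en-10-one | O=C1C=C(C)C[C@H](O)[C@@H]2[C@]1(C)CC[C@@]2(O)C(C)C | intermediate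
21 | 3,4-dimethoxybenzoyl chloride (veratroyl chloride) | COc1ccc(C(=O)Cl)cc1OC | starting material
22 | 4β-hydroxy-10-oxo-5αH-dauc-8-en-6α-yl 3,4-dimethoxybenzoate | O=C1C=C(C)C[C@H](OC(=O)c3ccc(OC)c(OC)c3)[C@@H]2[C@]1(C)CC[C@@]2(O)C(C)C | intermediate
23 | 4β,10β-dihydroxy-5αH-dauc-8-en-6α-yl 3,4-dimethoxybenzoate | O[C@H]1C=C(C)C[C@H](OC(=O)c3ccc(OC)c(OC)c3)[C@@H]2[C@]1(C)CC[C@@]2(O)C(C)C | intermediate
24 | (2Z)-2-methylbut-2-enoic acid (angelic acid) | C/C=C(/C)C(=O)O | starting material
25 | (3R,3aS,4S,8R,8aS)-3-hydroxy-6,8a-dimethyl-8-{[(2Z)-2-methylbut-2-enoyl]oxy}-3-(propan-2-yl)-1,2,3,3a,4,5,8,8a-octahydroazulen-4-yl 3,4-dimethoxybenzoate | C/C=C(/C)C(=O)O[C@@H]1C=C(C)C[C@H](OC(=O)c2ccc(OC)c(OC)c2)[C@@H]2[C@]1(C)CC[C@@]2(O)C(C)C | target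

**Totals**

Total step count: 16. Longest linear sequence: 15 steps (steps 1, 2, 4–16, from crotonaldehyde).

**Steps most likely to fail**

Step 11. After the first C–C bond (C1–C5) the silyloxocarbenium ion may be quenched, or close through oxygen, before C7 reaches C8; the ring-fusion selectivity also rests on a transition-state argument. The fallback sets out from 15 and makes the two bonds in separate operations. TESOTf (1.1 equiv) with 2,6-di-tert-butyl-4-methylpyridine in CH2Cl2 at −78 °C, followed by aqueous work-up, should stop at the cyclopentane that holds only the C1–C5 bond, the monocyclic silyl ether dione F1 (C6 methyl ketone, C10 propenyl ketone, O4 silylated). Kinetic deprotonation of the methyl ketone with LDA at −78 °C, warming so that the enolate adds to the enone (7-endo-trig intramolecular Michael addition, C7 to C8), and trapping of the resulting C10 enolate with TESCl should give 17, where the route is rejoined.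

Step 15. The facial selectivity of hydride addition at C10 may be low or reversed, since the prediction rests only on the pseudoaxial C1 methyl group. The fallback sets out from 22 and switches from invertive to retentive esterification for whatever share is formed of the epimeric 10α-alcohol F2. F2 is separated and acylated by the mixed anhydride F3, made in the flask from 24 and 2,4,6-trichlorobenzoyl chloride (Et3N, toluene, 80 °C, no DMAP, to keep the Z geometry); this gives 25 directly. The 10β-epimer 23 continues through step 16, so both epimers converge on 25.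

Step 16. Elimination to the diene or allylic transposition (SN2′ or ionisation) may compete with SN2 inversion at the hindered, neopentyl-type allylic carbinol, and the weakly acidic angelic acid is a sluggish partner. The fallback sets out from 23 and separates inversion from angeloylation. A Mitsunobu reaction with the more acidic 4-nitrobenzoic acid should give the inverted 10α 4-nitrobenzoate F4. Mild methanolysis (K2CO3, MeOH, 0 °C) cleaves this activated ester in the presence of the electron-rich veratrate and frees the 10α-alcohol F2 named under step 15. Retentive acylation with the mixed anhydride F3, as described there, then gives 25.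

**Further compounds**

F1 | step 11 | (2E)-1-{2-acetyl-1-methyl-3-(propan-2-yl)-3-[(triethylsilyl)oxy]cyclopentyl}but-2-en-1-one with the C1, C4 and C5 configurations of 17 | CC(=O)[C@@H]1[C@@](C)(C(=O)/C=C/C)CC[C@@]1(O[Si](CC)(CC)CC)C(C)C
F2 | step 15 | 4β,10α-dihydroxy-5αH-dauc-8-en-6α-yl 3,4-dimethoxybenzoate | O[C@@H]1C=C(C)C[C@H](OC(=O)c3ccc(OC)c(OC)c3)[C@@H]2[C@]1(C)CC[C@@]2(O)C(C)C
F3 | step 15 | (2Z)-2-methylbut-2-enoic 2,4,6-trichlorobenzoic anhydride | C/C=C(/C)C(=O)OC(=O)c1c(Cl)cc(Cl)cc1Cl
F4 | step 16 | 4β-hydroxy-10α-[(4-nitrobenzoyl)oxy]-5αH-dauc-8-en-6α-yl 3,4-dimethoxybenzoate | O=C(O[C@@H]1C=C(C)C[C@H](OC(=O)c3ccc(OC)c(OC)c3)[C@@H]2[C@]1(C)CC[C@@]2(O)C(C)C)c1ccc(cc1)[N+](=O)[O-]
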